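**Retrosynthetic overview**
1. Last bond: the CH2 bridge between the two pyranone C3 positions, made by a Mannich / retro-Mannich–Michael union of the tetralone monomer with its own dehydrated (naphthalene) form.
2. Tetralone ring: one-carbon oxidative ring expansion of a cyclopropanated indanone silyl enol ether (ring-fusion bond scission, O2 capture) installs the tertiary 3-OH; the naphthalene half comes from acid dehydration of the same monomer.
3. C4 stereocentre: copper hydride enantioselective 1,4-hydrosilylation of a 2-phenyl-3-pyranonyl indenone.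
4. Indenone: rhodium-catalysed C–H annulation of 2-(benzyloxy)benzaldehyde (from phenol) with a 6-(phenylethynyl)pyranone (from two molecules of malonyl dichloride and phenylacetylene).
5. Ring order: pyranone, indenone five-membered ring, cyclopropane, six-membered tetralone (ring expansion), naphthalene (dehydration), dimer.

Assumption: paraformaldehyde is counted as formaldehyde, and the ligand enantiomer named in step 7 is assigned by analogy (its antipode is used if the first run shows the opposite sense).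

**Step 1**
Reactants: 1 phenol; 2 formaldehyde (as paraformaldehyde)
Product: 3 2-hydroxybenzaldehyde
Conditions: MgCl2, Et3N, (CH2O)n, MeCN, reflux
Reagents that add atoms: none
Why: Magnesium-phenoxide-directed ortho-formylation (Casiraghi–Skattebøl type) gives only the ortho aldehyde, a second equivalent of formaldehyde serving as hydride acceptor.

**Step 2**
Reactants: 3 2-hydroxybenzaldehyde
Product: 4 2-(benzyloxy)benzaldehyde
Conditions: BnBr, K2CO3, DMF, rt
Reagents that add atoms: benzyl bromide, BrCc1ccccc1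
Why: Williamson ether synthesis; the benzyl ether survives every later step and is removed by hydrogenolysis in step 10.

**Step 3**
Reactants: 5 malonyl dichloride (two molecules)
Product: 8 6-chloro-4-hydroxy-2H-pyran-2-one, via acid chloride 6 (not isolated), via carboxylic acid 7 (not isolated)
Conditions: neat, 25 °C, 4 d; then H2O (1.5 equiv), 1,4-dioxane, 60 °C
Reagents that add atoms: malonyl dichloride (the second molecule of 5), O=C(Cl)CC(=O)Cl
Why: Self-condensation of two molecules of malonyl dichloride (C-acylation of one by the other, O-cyclisation of the enolised acid chloride, loss of two HCl) gives the 3-chlorocarbonyl pyranone 6; water hydrolyses it to acid 7, which decarboxylates on mild heating as a vinylogous β-keto acid.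

**Step 4**
Reactants: 8 6-chloro-4-hydroxy-2H-pyran-2-one
Product: 9 4-(benzyloxy)-6-chloro-2H-pyran-2-one
Conditions: BnOH, PPh3, DIAD, THF, 0 °C to rt
Reagents that add atoms: benzyl alcohol, OCc1ccccc1
Why: Mitsunobu O-alkylation of the acidic 4-hydroxyl (pKa about 5) gives the 4-alkoxy-2-pyranone regioselectively.

**Step 5**
Reactants: 9 4-(benzyloxy)-6-chloro-2H-pyran-2-one; 10 phenylacetylene
Product: 11 4-(benzyloxy)-6-(phenylethynyl)-2H-pyran-2-one
Conditions: PdCl2(PPh3)2 (3 mol%), CuI (copper iodide, 5 mol%), Et3N, THF, 40 °C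
Reagents that add atoms: none
Why: Sonogashira coupling; the C6–Cl bond is a vinylogous acid chloride and adds readily to zerovalent palladium.

**Step 6**
Reactants: 4 2-(benzyloxy)benzaldehyde; 11 4-(benzyloxy)-6-(phenylethynyl)-2H-pyran-2-one
Product: 14 7-(benzyloxy)-3-[4-(benzyloxy)-2-oxo-2H-pyran-6-yl]-2-phenyl-1H-inden-1-one, via nitrone 12 (not isolated), via ketimine 13 (not isolated)
Conditions: t-BuNHOH, MgSO4, CH2Cl2, rt; then [Cp*Rh(MeCN)3](SbF6)2 (5 mol%), 1,4-dioxane, 80 °C; then 1 M HCl
Reagents that add atoms: none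
Why: Nitrone-directed ortho C–H activation by trivalent rhodium, alkyne insertion, addition of the alkenyl–rhodium to the nitrone carbon, N–O cleavage (internal oxidant) and imine hydrolysis give the indenone (C–H annulation); the benzyloxy group blocks one ortho site, and rhodium binds the phenyl-bearing alkyne carbon (as with aryl alkynoates), so phenyl ends at C2 and the pyranone at C3.

**Step 7**
Reactants: 14 7-(benzyloxy)-3-[4-(benzyloxy)-2-oxo-2H-pyran-6-yl]-2-phenyl-1H-inden-1-one
Product: 15 (1R)-4-(benzyloxy)-1-[4-(benzyloxy)-2-oxo-2H-pyran-6-yl]-3-{[dimethyl(phenyl)silyl]oxy}-2-phenyl-1H-indene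
Conditions: Cu(OAc)2·H2O (5 mol%), (R)-DTBM-SEGPHOS (5.5 mol%), PhMe2SiH (2 equiv), toluene, 0 °C to rt, no base or alcohol additive
Reagents that add atoms: dimethyl(phenyl)silane, C[SiH](C)c1ccccc1
Why: Ligand-controlled copper hydride conjugate reduction (enantioselective 1,4-hydrosilylation) delivers hydride to one face of C3 of the indenone and sets the stereocentre that becomes C4 of the tetralone; σ-bond metathesis with the silane traps the enolate as the silyl enol ether under base-free conditions, so the acidic C–H does not epimerise.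

**Step 8**
Reactants: 15 silyl enol ether (as named in step 7); 16 diiodomethane
Product: 17 (1aR,6R,6aS)-2-(benzyloxy)-6-[4-(benzyloxy)-2-oxo-2H-pyran-6-yl]-1a-{[dimethyl(phenyl)silyl]oxy}-6a-phenyl-1,1a,6,6a-tetrahydrocyclopropa[a]indene (cyclopropane CH2 anti to the pyranonyl group)
Conditions: Et2Zn (3 equiv), 16 (6 equiv), CH2Cl2, 0 °C to rt
Reagents that add atoms: none
Why: Simmons–Smith (Furukawa) cyclopropanation of the electron-rich silyl enol ether from the face anti to the pyranonyl substituent; both new centres are erased in step 9.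

**Step 9**
Reactants: 17 siloxycyclopropane (as named in step 8)
Product: 20 (3R,4R)-8-(benzyloxy)-4-[4-(benzyloxy)-2-oxo-2H-pyran-6-yl]-3-hydroxy-3-phenyl-3,4-dihydronaphthalen-1(2H)-one, via cyclopropanol 18 (not isolated), via hydroperoxide 19 (not isolated)
Conditions: TBAF (1.05 equiv), AcOH (1.1 equiv), THF, 0 °C; then Mn(acac)3 (10 mol%), O2 (1 atm), 0 °C to rt; then PPh3 (1.2 equiv), 0 °C
Reagents that add atoms: dioxygen, O=O
Why: Proposed new method: fluoride unmasks the cyclopropanol, whose trivalent manganese alkoxide fragments at the ring-fusion C–C bond (strain release, tertiary benzylic β-keto radical), enlarging the five-membered ring to the tetralone; the planar radical captures O2 on the face anti to the pseudo-axial pyranonyl group at C4, which sets (3R) with OH trans to the pyranone, and PPh3 reduces the hydroperoxide to the tertiary alcohol; the closest known reactions are the Saegusa–Ito FeCl3 ring expansion of siloxycyclopropanes and the manganese-catalysed aerobic opening of simple monocyclic cyclopropanols to β-peroxy ketones, neither shown for a ring-fused 1a-aryl cyclopropanol with stereocontrolled oxygen capture.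

**Step 10**
Reactants: 20 bis-benzyl ether (as named in step 9)
Product: 21 (3R,4R)-3,8-dihydroxy-4-(4-hydroxy-2-oxo-2H-pyran-6-yl)-3-phenyl-3,4-dihydronaphthalen-1(2H)-one
Conditions: H2 (1 atm), 10% Pd/C, EtOAc, rt, 1 h
Reagents that add atoms: none
Why: Neutral hydrogenolysis cleaves both benzyl ethers, while the tertiary benzylic alcohol, the chelated aryl ketone and the pyranone are not reduced under these short, neutral conditions.

**Step 11**
Reactants: 21 tetralone monomer (as named in step 10), half of the material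
Product: 22 6-(4,5-dihydroxy-2-phenylnaphthalen-1-yl)-4-hydroxy-2H-pyran-2-one
Conditions: TsOH·H2O (10 mol%), toluene/THF, 70 °C
Reagents that add atoms: none
Why: Acid-catalysed dehydration of the β-hydroxy ketone and tautomerisation to the naphthol (aromatisation-driven) deliberately erases both stereocentres to give the achiral half.

**Step 12**
Reactants: 21 tetralone monomer; 22 naphthalene monomer; 23 N,N-dimethylmethyleneiminium iodide (Eschenmoser's salt)
Product: 26 wailupemycin I, via Mannich base 24 (not isolated), via methylene pyrandione 25 (not isolated)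
Conditions: 23 (1.0 equiv), MeCN, 0 °C to rt, 1 h; then 22 (1.2 equiv), NaOAc (1.1 equiv), 60 °C
Reagents that add atoms: none
Why: Mannich reaction at the enolic C3 of the pyranone of 21, retro-Mannich elimination to the 3-methylene-pyran-2,4-dione and Michael addition of the pyranone C3 of 22 give the mixed methylene-bridged dimer; the staged addition avoids the homodimers and the (3R,4R) centres are untouched.

**Compound list**
1 | phenol | Oc1ccccc1 | starting material
2 | formaldehyde (used as paraformaldehyde) | C=O | starting material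
3 | 2-hydroxybenzaldehyde | O=Cc1ccccc1O | intermediate
4 | 2-(benzyloxy)benzaldehyde | O=Cc1ccccc1OCc1ccccc1 | intermediate
5 | malonyl dichloride | O=C(Cl)CC(=O)Cl | starting material
6 | 6-chloro-4-hydroxy-2-oxo-2H-pyran-3-carbonyl chloride | O=C(Cl)c1c(O)cc(Cl)oc1=O | intermediate
7 | 6-chloro-4-hydroxy-2-oxo-2H-pyran-3-carboxylic acid | O=C(O)c1c(O)cc(Cl)oc1=O | intermediate
8 | 6-chloro-4-hydroxy-2H-pyran-2-one | O=c1cc(O)cc(Cl)o1 | intermediate
9 | 4-(benzyloxy)-6-chloro-2H-pyran-2-one | O=c1cc(OCc2ccccc2)cc(Cl)o1 | intermediate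
10 | phenylacetylene | C#Cc1ccccc1 | starting material
11 | 4-(benzyloxy)-6-(phenylethynyl)-2H-pyran-2-one | O=c1cc(OCc2ccccc2)cc(C#Cc2ccccc2)o1 | intermediate
12 | (Z)-1-[2-(benzyloxy)phenyl]-N-tert-butylmethanimine N-oxide | [O-]/[N+](=C\c1ccccc1OCc1ccccc1)C(C)(C)C | intermediate
13 | N-tert-butyl imine of 14 (C1=N–t-Bu in place of C1=O) | CC(C)(C)N=C1C(c2ccccc2)=C(c2cc(OCc3ccccc3)cc(=O)o2)c2cccc(OCc3ccccc3)c21 | intermediate
14 | 7-(benzyloxy)-3-[4-(benzyloxy)-2-oxo-2H-pyran-6-yl]-2-phenyl-1H-inden-1-one | O=C1C(c2ccccc2)=C(c2cc(OCc3ccccc3)cc(=O)o2)c2cccc(OCc3ccccc3)c21 | intermediate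
15 | (1R)-4-(benzyloxy)-1-[4-(benzyloxy)-2-oxo-2H-pyran-6-yl]-3-{[dimethyl(phenyl)silyl]oxy}-2-phenyl-1H-indene | C[Si](C)(OC1=C(c2ccccc2)[C@H](c2cc(OCc3ccccc3)cc(=O)o2)c2cccc(OCc3ccccc3)c21)c1ccccc1 | intermediate
16 | diiodomethane | ICI | starting material
17 | (1aR,6R,6aS)-2-(benzyloxy)-6-[4-(benzyloxy)-2-oxo-2H-pyran-6-yl]-1a-{[dimethyl(phenyl)silyl]oxy}-6a-phenyl-1,1a,6,6a-tetrahydrocyclopropa[a]indene | C[Si](C)(O[C@]12C[C@@]1(c1ccccc1)[C@H](c1cc(OCc3ccccc3)cc(=O)o1)c1cccc(OCc3ccccc3)c12)c1ccccc1 | intermediate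
18 | (1aR,6R,6aS)-2-(benzyloxy)-6-[4-(benzyloxy)-2-oxo-2H-pyran-6-yl]-6a-phenyl-1,1a,6,6a-tetrahydrocyclopropa[a]inden-1a-ol | O[C@]12C[C@@]1(c1ccccc1)[C@H](c1cc(OCc3ccccc3)cc(=O)o1)c1cccc(OCc3ccccc3)c12 | intermediate
19 | (3R,4S)-8-(benzyloxy)-4-[4-(benzyloxy)-2-oxo-2H-pyran-6-yl]-3-hydroperoxy-3-phenyl-3,4-dihydronaphthalen-1(2H)-one (OOH trans to the pyranone; may sit as its cyclic peroxy hemiketal) | O=C1C[C@](OO)(c2ccccc2)[C@H](c2cc(OCc3ccccc3)cc(=O)o2)c2cccc(OCc3ccccc3)c21 | intermediate
20 | (3R,4R)-8-(benzyloxy)-4-[4-(benzyloxy)-2-oxo-2H-pyran-6-yl]-3-hydroxy-3-phenyl-3,4-dihydronaphthalen-1(2H)-one | O=C1C[C@](O)(c2ccccc2)[C@H](c2cc(OCc3ccccc3)cc(=O)o2)c2cccc(OCc3ccccc3)c21 | intermediate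
21 | (3R,4R)-3,8-dihydroxy-4-(4-hydroxy-2-oxo-2H-pyran-6-yl)-3-phenyl-3,4-dihydronaphthalen-1(2H)-one | O=C1C[C@](O)(c2ccccc2)[C@H](c2cc(O)cc(=O)o2)c2cccc(O)c21 | intermediate
22 | 6-(4,5-dihydroxy-2-phenylnaphthalen-1-yl)-4-hydroxy-2H-pyran-2-one | O=c1cc(O)cc(-c2c(-c3ccccc3)cc(O)c3c(O)cccc23)o1 | intermediate
23 | N,N-dimethylmethyleneiminium iodide | C[N+](C)=C.[I-] | starting material
24 | (3R,4R)-4-{3-[(dimethylamino)methyl]-4-hydroxy-2-oxo-2H-pyran-6-yl}-3,8-dihydroxy-3-phenyl-3,4-dihydronaphthalen-1(2H)-one | O=C1C[C@](O)(c2ccccc2)[C@H](c2cc(O)c(CN(C)C)c(=O)o2)c2cccc(O)c21 | intermediate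
25 | (3R,4R)-3,8-dihydroxy-4-(3-methylene-2,4-dioxo-3,4-dihydro-2H-pyran-6-yl)-3-phenyl-3,4-dihydronaphthalen-1(2H)-one | O=C1C[C@](O)(c2ccccc2)[C@H](C2=CC(=O)C(=C)C(=O)O2)c2cccc(O)c21 | intermediate
26 | wailupemycin I, (3R,4R) tetralone unit linked by CH2 between the two pyranone C3 positions to the naphthalene unit | O=C1C[C@](O)(c2ccccc2)[C@H](c2cc(O)c(Cc3c(O)cc(-c4c(-c5ccccc5)cc(O)c5c(O)cccc45)oc3=O)c(=O)o2)c2cccc(O)c21 | target

**Step count and risks**
Total step count: 12.
Longest linear sequence: 10 steps (from 5 through steps 3, 4, 5, 6, 7, 8, 9, 10, 11, 12).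

Three steps most likely to fail:

**Step 9 (the proposed new ring expansion).** Risks are scission of the outer cyclopropane bond, poor facial control in oxygen capture, or dehydration of the product. The fallback uses known chemistry and runs from 17 back to 20. Compound 17 is desilylated (TBAF, AcOH) and the cyclopropanol 18 is isolated. It is then opened with stoichiometric Mn(acac)3 under argon in the presence of TEMPO, the known radical ring opening of cyclopropanols by trivalent manganese with nitroxide capture. The ring-enlarged tertiary radical couples with the nitroxide anti to the pyranonyl group to give (3R,4S)-8-(benzyloxy)-4-[4-(benzyloxy)-2-oxo-2H-pyran-6-yl]-3-phenyl-3-[(2,2,6,6-tetramethylpiperidin-1-yl)oxy]-3,4-dihydronaphthalen-1(2H)-one F8. Zn dust in AcOH/THF then cleaves the N–O bond to give 20. This replaces the catalytic aerobic chain and peroxide reduction by radical–radical coupling and reductive N–O cleavage.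

**Step 7 (copper hydride reduction of a tetrasubstituted indenone that carries a reducible pyranone).** The fallback uses known chemistry and runs from 14 back to 15. Corey–Bakshi–Shibata reduction of the ketone ((S)-2-methyl-CBS-oxazaborolidine or its antipode, chosen to give the (1R) alcohol; BH3·SMe2, toluene, −40 °C) gives (1R)-7-(benzyloxy)-3-[4-(benzyloxy)-2-oxo-2H-pyran-6-yl]-2-phenyl-1H-inden-1-ol F6. DABCO in THF at 40 °C effects the suprafacial 1,3-hydrogen shift known for 3-aryl indenols, moving the C1 hydrogen to C3 on the same face, and gives (2R,3S)-7-(benzyloxy)-3-[4-(benzyloxy)-2-oxo-2H-pyran-6-yl]-2-phenyl-2,3-dihydro-1H-inden-1-one F7. KHMDS then PhMe2SiCl at −78 °C in THF (enolisation at C2 only) gives 15.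

**Step 6 (regiochemistry of alkyne insertion and tolerance of the pyranone).** The fallback uses known chemistry, a polarity-matched Heck arylation of a preformed 2-phenylindenone, and runs from 1 and 9 back to 14. Phenol 1 is acylated with 3-chloropropanoyl chloride to phenyl 3-chloropropanoate F1. An AlCl3 melt at 170 °C (Fries rearrangement, then intramolecular Friedel–Crafts alkylation) gives 7-hydroxy-2,3-dihydro-1H-inden-1-one F2, and BnBr/K2CO3 gives 7-(benzyloxy)-2,3-dihydro-1H-inden-1-one F3. Pd(OAc)2/XPhos/NaOtBu α-arylation with bromobenzene gives racemic 7-(benzyloxy)-2-phenyl-2,3-dihydro-1H-inden-1-one F4, which DDQ in 1,4-dioxane dehydrogenates to 7-(benzyloxy)-2-phenyl-1H-inden-1-one F5. Heck reaction of F5 with chloropyranone 9 (Pd(OAc)2, Bu4NCl, NaHCO3, DMF, 80 °C) puts the pyranonyl group on the enone β-carbon. After epimerisation through the oxygen-bound palladium enolate and β-hydride elimination it gives 14.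

**Further compounds**
F1 | step 6 | phenyl 3-chloropropanoate | O=C(CCCl)Oc1ccccc1
F2 | step 6 | 7-hydroxy-2,3-dihydro-1H-inden-1-one | O=C1CCc2cccc(O)c21
F3 | step 6 | 7-(benzyloxy)-2,3-dihydro-1H-inden-1-one | O=C1CCc2cccc(OCc3ccccc3)c21
F4 | step 6 | 7-(benzyloxy)-2-phenyl-2,3-dihydro-1H-inden-1-one (racemic) | O=C1C(c2ccccc2)Cc2cccc(OCc3ccccc3)c21
F5 | step 6 | 7-(benzyloxy)-2-phenyl-1H-inden-1-one | O=C1C(c2ccccc2)=Cc2cccc(OCc3ccccc3)c21
F6 | step 7 | (1R)-7-(benzyloxy)-3-[4-(benzyloxy)-2-oxo-2H-pyran-6-yl]-2-phenyl-1H-inden-1-ol | O[C@@H]1C(c2ccccc2)=C(c2cc(OCc3ccccc3)cc(=O)o2)c2cccc(OCc3ccccc3)c21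
F7 | step 7 | (2R,3S)-7-(benzyloxy)-3-[4-(benzyloxy)-2-oxo-2H-pyran-6-yl]-2-phenyl-2,3-dihydro-1H-inden-1-one | O=C1[C@@H](c2ccccc2)[C@H](c2cc(OCc3ccccc3)cc(=O)o2)c2cccc(OCc3ccccc3)c21
F8 | step 9 | (3R,4S)-8-(benzyloxy)-4-[4-(benzyloxy)-2-oxo-2H-pyran-6-yl]-3-phenyl-3-[(2,2,6,6-tetramethylpiperidin-1-yl)oxy]-3,4-dihydronaphthalen-1(2H)-one | O=C1C[C@](ON2C(C)(C)CCCC2(C)C)(c2ccccc2)[C@H](c2cc(OCc3ccccc3)cc(=O)o2)c2cccc(OCc3ccccc3)c21
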